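If the rate in Saturday's flask follows the substrate present, then halving the charge, with gas and temperature held, leaves the fraction converted per hour unchanged. If the rate stays the same in molar terms, that fraction is twice as large. The next run should separate these two cases.

in all of them: gas 2.5 mM (held)

| charge | substrate | temperature | remark | time |
|---|---|---|---|---|
| Saturday's | 0.086 M | 5 °C | run made earlier |  |
| violet | 0.043 M | 5 °C |  | 40 h |
| green | 0.043 M | 45 °C |  | 40 h |
| ochre | 0.043 M | 25 °C |  | 40 h |
| teal | 0.043 M | 65 °C |  | 40 h |

- Saturday's (time / h: product / %, substrate / %): 0.667: 0, 99.3; 1.00: 0.4, 99.5; 1.33: 0, 98.9; 2.50: 1.3, 98.9; 3.00: 1.4, 98.1; 5.00: 3.3, 97.3; 8.00: 5.7, 95.0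

(each reading ± 0.5 percentage points)

- at the start none of the gas is in solution
- the earlier runs do not show what temperature does; that part of a forecast is a guess

- the flask that comes out highest in amount of product, in percent of the substrate charged, or "all alike" when all lie within 1.5 percentage points (violet / green / ochre / teal / all alike)
- product at the end, in percent of the substrate charged, violet
- product at the end, in percent of the substrate charged, green
- product at the end, in percent of the substrate charged, ochre
- product at the end, in percent of the substrate charged, teal

At the start none of the gas is in solution, so I read Saturday's slope only from 2.50 h to 8.00 h, where product goes from 1.3% to 5.7%. With the gas held, I divide this rate of conversion by the substrate present, read as 97.3%. That gives the pseudo-first-order constant k′, the fraction of the remaining substrate converted per hour, read as 0.00822 h⁻¹.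

For violet, I then reckon the conversion as one minus exp(−k′t), which gives 28.0% at 40 h. A rate unchanged in molar terms gives 64.0%. The two cases lie 36 percentage points apart against a scatter of 0.5 points, so I keep violet at 0.043 M, 5 °C and 40 h. The earlier runs do not show what temperature does, so I put no figure of my own on the warmer flasks.

The forecast names teal as highest, with 33% for violet, 80% for ochre, 95% for green and 97% for teal. Of violet it says: “I lean towards the lower end”. Its violet figure stands above mine.

The flasks give 29.9% for violet, 45.3% for ochre, 37.4% for green and 29.9% for teal, so ochre comes out highest.

    substrate + reagent ⇌ product + by-product (K = 11.0, k = 0.0880 L mol⁻¹ min⁻¹, Ea = 62.0 kJ mol⁻¹, ΔH = −21.0 kJ mol⁻¹)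
    gas ⇌ reagent, rate k2*(csat - [reagent]) (kL = 0.00950 min⁻¹)
    crystals ⇌ by-product, rate k3*(cs3 - [by-product]) while solid is left; crystals form when [by-product] > cs3 (solubility = 14.0 mM, k = 0.00450 min⁻¹)
    (constants at 5 °C)

Violet's 29.9% lies 1.9 points above my 28.0% and below 64.0%. Violet read at 6.0 d, with all amounts and the temperature held, comes to 69.4% by my k′. That reading holds 59.4% product, with 41% of the substrate left, and k′ reckoned back from it, as an average over the run, is 0.00625 h⁻¹.

The readings were generated by integration from invented constants; noise was put on by code.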